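Remark on the chemistry (assumption): compounds 1, 11, 12 and 23 are taken as purchasable. Positions are given in flavan numbering (O1, C2, C3, C4, C4a, C5–C8, C8a), also for open-chain precursors. Bn = benzyl, TBS = tert-butyldimethylsilyl, TIPS = triisopropylsilyl, Ar = 3,4,5-tris(benzyloxy)phenyl.

## Analysis of the target

Epigallocatechin 7-O-gallate (25) is a flavan: a chroman (benzo ring A fused to the oxygen heterocycle, ring C) with a 3,4,5-trihydroxyphenyl ring B on C2, a hydroxyl on C3 and a galloyl ester on O7. C2 and C3 are the only stereocentres, both R, with the aryl group and the hydroxyl cis on ring C. C2 is benzylic and bound to O1, so it can ionise, and with a free para-hydroxyl on ring B it epimerises in base. The molecule carries seven free phenolic hydroxyls (two pyrogallol units that oxidise in air) and an aryl ester that nucleophiles cleave. Ring A is very electron-rich at C6, C8 and at the benzylic C4. The synthesis is hard for two reasons: the cis-2,3 relation must be set in one absolute sense, and ring A is a phloroglucinol whose three meta oxygens have three different roles (O1 closes ring C, O5 stays free, O7 is acylated). A route through a preformed 5,7-dihydroxyflavan or a phloroglucinol ether would have to tell nearly equivalent positions apart. The strategy rests on the pattern of ring A itself: C4 sits on C4a, flanked by the carbons that bear O1 and O5 and para to the carbon that bears O7. A benzene ring built from an alkoxy-substituted vinylketene and an ynol ether that carries the C4–C3–C2 chain has exactly this pattern, so O7 is differentiated when the ring is made.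

## Retrosynthetic reasoning

25 from 24. All phenols and O3 are carried as benzyl ethers. The last step is then a neutral hydrogenolysis, which should spare the aryl ester and the C2–O1 bond. No acid or base is needed once the ester is in place.

24 from 22 and 23. The ester C–O7 bond is cut late, because the aryl ester is the most fragile function of the target. The forward step needs O7 to be the only free hydroxyl, which 22 provides.

22 from 21, and 21 from 20. O7 travels as an allyl ether, and O5 is benzylated before the allyl group is removed. The allyl ether is removed by palladium catalysis under neutral conditions in the presence of benzyl ethers. A 4-methoxybenzyl group at O7 was considered and rejected. Its oxidative removal would compete with oxidation at C4 of a 5,7-dioxygenated flavan, and its acidic removal would release a benzylic cation next to the nucleophilic ring A.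

20 from 19. The O1–C2 bond is cut. C2 is the benzylic carbinol carbon of an erythro chain, and closure with inversion turns erythro into 2,3-cis. In 19 the two ring A hydroxyls next to C4a are equivalent, so either one closes to the same chroman and the other becomes O5–H. The forward reaction must be a clean SN2 displacement without ionisation at C2.

19 from 18. Both silyl groups are removed together, so no selective deprotection is required.

18 from 10 and 13 (key disconnection). Ring A is taken apart into cyclobutenone 13, which supplies C6, C7, C8, C8a, O1 and O7, and siloxyalkyne 10, which supplies C4a, C5 and O5 together with the whole C4–C3–C2–ring B chain. The bonds cut are C4a–C8a and C5–C6 between the fragments, and C8–C8a, which the final electrocyclisation re-forms. The cut is made here because the three oxygens then originate from three different functions (ketone, vinylogous ester, ynol ether) and are distinguishable from the outset. Both stereocentres are already in the alkyne and are only spectators. The forward cascade has to be regioselective in the cycloaddition step.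

13 from 11 and 12. The alkoxy group of the vinylogous ester is exchanged.

10 from 7. The C5–O5 bond is cut: the terminal alkyne is oxidised at carbon through its acetylide to an ynolate, which is silylated on oxygen.

7 from 6, 6 from 5, 5 from 4. The bond between C4 and the alkyne carbon is cut, which leads back to a terminal epoxide opened at its CH2 carbon by a silyl-capped acetylide. The oxygen set free becomes O3 and is benzylated without base. The carbon-bound silyl group is then removed.

4 from 3, 3 from 2, 2 from 1. The silyl ether 4 comes from erythro epoxy alcohol 3. 3 is taken from racemic allylic alcohol 2 by kinetic resolution through asymmetric epoxidation, which fixes both stereocentres in one operation. 2 arises by forming the C2–C3 bond through addition of a vinyl nucleophile to aldehyde 1.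

## Alternatives that were turned down

Alternative 1: O1–C2 and C3–C4 are cut together, so that ring C falls apart into a ring A heterodiene and a ring B alkene. In the forward direction, anodic oxidation of thioether A2 would expel the sulfur group and unmask ortho-quinone methide A3. A3 is expected to add the (Z)-alkenylboronate A4 in a (4+2) cycloaddition to give the cis-3-borylchroman A1, and oxidation of the C–B bond with retention would then install O3.
- For: this is the most convergent plan, since both aryl sectors and the gallate are in place before ring C closes. The cis relation follows from suprafacial addition to a Z-alkene, and the polarity of the partners places the benzylic carbon on O1.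
- Against: the absolute configuration must be induced by a chiral diol on boron (whichever enantiomer gives the drawn configuration of A1) that is remote from the new stereocentres, so facial selectivity is open. The Z-alkene must not isomerise under oxidising conditions, or the cis relation is lost. The anode has to oxidise the sulfide in the presence of three electron-rich aryl rings and free phenols, and A1 is itself easily oxidised. A2 still requires one of three ring A hydroxyls to be galloylated selectively.
- Comparison: Alternative 1 is shorter and more convergent, which is conceded. The chosen route spends more steps but takes the absolute configuration from a reagent-controlled epoxidation and a stereospecific displacement, and it builds the O5/O7 difference into ring A.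

Alternative 2: C3–C4 and C4–C4a are cut, with C4 inserted as one carbon into the five-membered ketone A6. In the forward direction, a silyl diazomethane reagent adds to the C3 carbonyl of A6 under Lewis acid activation, the ring A carbon migrates, and protodesilylation gives chroman-3-one A5.
- For: the sequence is short, and ketones such as A6 come from standard benzofuranone chemistry. A 3-ketone is the classical entry to cis-flavan-3-ols by hydride delivery anti to the C2 aryl group. The configurationally labile C2 could even be used in an asymmetric reduction with dynamic kinetic resolution.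
- Against: A5 is formed racemic, and its C2 (alpha to the ketone, benzylic and on oxygen) invites enolisation and ring opening. The migration must choose the aryl carbon over the oxygenated C2, which would give the isomeric chroman-4-one. The carbonyl of A6 is deactivated by two oxygen donors on ring A. The aryl ester must survive Lewis acid and hydride, and the 5-O/7-O distinction still has to be made on a symmetric ring A precursor.
- Comparison: Alternative 2 is stronger in step count and in how reliably the cis relation follows from the ketone. The chosen route offers a mechanistically fixed regiochemistry and a defined absolute configuration before ring C exists.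

Alternative 3: the C3–C4 bond is cut as an alkene, and ring C is closed by metathesis of diene A8. In the forward direction, a ruthenium carbene catalyst of the second generation joins the ring A styrene to the 1,1-disubstituted enol ether and gives 2H-chromene A7. Hydrogenation of the enol ether from the face opposite the C2 aryl group would then set C3.
- For: only C2 needs asymmetric synthesis, and C3 follows by substrate control. Metathesis to 2H-chromenes is established, and the O7 silyl ether is already distinct.
- Against: cyclisation onto an electron-rich 1,1-disubstituted enol ether to give a trisubstituted enol ether is a slow case of metathesis, and initiation at the enol ether gives an unreactive alkoxycarbene. The C2–H of A7 and A8 is allylic, benzylic and alpha to oxygen, so ruthenium hydride isomerisation or electrocyclic opening of the chromene can racemise it. A8 needs a ring A with a vinyl group and three different oxygens, which brings back the regiochemical problem. Its aryl ether bond must be made at a hindered secondary carbon.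
- Comparison: the length is similar, and Alternative 3 has the advantage of one externally controlled stereocentre instead of two. The chosen route builds the ring A pattern without ambiguity and closes ring C by a displacement known on this substrate class.

Key step: step 9

## Route

Step 1
Reactants: 1 3,4,5-tris(benzyloxy)benzaldehyde
Product: 2 (±)-1-[3,4,5-tris(benzyloxy)phenyl]prop-2-en-1-ol
Conditions: CH2=CHMgBr, THF, −78 → 0 °C; H2O
Reagents that add atoms: vinylmagnesium bromide, C=C[Mg]Br
Why: Grignard 1,2-addition to a non-enolisable aryl aldehyde forms the C2–C3 bond; the carbinol is made racemic on purpose because the next step resolves it.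

Step 2
Reactants: 2 (±)-1-[3,4,5-tris(benzyloxy)phenyl]prop-2-en-1-ol
Product: 3 (S)-[(2R)-oxiran-2-yl][3,4,5-tris(benzyloxy)phenyl]methanol (erythro)
Conditions: Ti(OiPr)4 (cat.), L-(+)-diisopropyl tartrate (cat.), t-BuOOH (0.45 equiv), 4 Å MS, CH2Cl2, −20 °C
Reagents that add atoms: tert-butyl hydroperoxide, CC(C)(C)OO
Why: Sharpless kinetic resolution by titanium tartrate-catalysed asymmetric epoxidation: with the L-(+)-tartrate only the (R)-configured half of 2 should be epoxidised at a useful rate, with oxygen delivered anti to the carbinol substituent, which gives the erythro epoxy alcohol; the (S)-configured half of 2 is left and removed by chromatography. The new stereocentre (oxirane CH, R, the future C3) is set by the tartrate ligand; the carbinol carbon (future C2) keeps its geometry and is labelled S because the oxirane carbon now outranks the aryl group.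

Step 3
Reactants: 3 (S)-[(2R)-oxiran-2-yl][3,4,5-tris(benzyloxy)phenyl]methanol
Product: 4 tert-butyldimethyl{(S)-[(2R)-oxiran-2-yl][3,4,5-tris(benzyloxy)phenyl]methoxy}silane
Conditions: TBSCl, imidazole, DMF, 0 °C → rt
Reagents that add atoms: tert-butyldimethylsilyl chloride, CC(C)(C)[Si](C)(C)Cl
Why: Silylation of the secondary benzylic hydroxyl with the silyl chloride and imidazole; a silyl triflate is avoided because it would activate the epoxide towards opening or aryl migration.

Step 4
Reactants: 4 tert-butyldimethyl{(S)-[(2R)-oxiran-2-yl][3,4,5-tris(benzyloxy)phenyl]methoxy}silane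
Product: 5 (1S,2R)-1-(TBS-oxy)-5-(trimethylsilyl)-1-[3,4,5-tris(benzyloxy)phenyl]pent-4-yn-2-ol
Conditions: Me3SiC≡CH, n-BuLi, THF, −78 °C; BF3·OEt2; then 4, −78 °C
Reagents that add atoms: ethynyltrimethylsilane, C#C[Si](C)(C)C
Why: Yamaguchi–Hirao alkynylation: the alkynyl borate formed at −78 °C opens the monosubstituted epoxide by SN2 attack at the CH2 terminus, so neither stereocentre is touched and the oxirane oxygen becomes the C3 hydroxyl. Low temperature and the ethereal solvent should keep the Lewis acid from ionising the silyl-protected benzylic carbinol.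

Step 5
Reactants: 5 (1S,2R)-1-(TBS-oxy)-5-(trimethylsilyl)-1-[3,4,5-tris(benzyloxy)phenyl]pent-4-yn-2-ol
Product: 6 tert-butyl{[(1S,2R)-2-(benzyloxy)-5-(trimethylsilyl)-1-[3,4,5-tris(benzyloxy)phenyl]pent-4-yn-1-yl]oxy}dimethylsilane
Conditions: 2-benzyloxy-1-methylpyridinium triflate, MgO, PhCF3, 85 °C
Reagents that add atoms: 2-benzyloxy-1-methylpyridinium triflate, C[n+]1ccccc1OCc1ccccc1.[O-]S(=O)(=O)C(F)(F)F
Why: O-Benzylation by thermal benzyl transfer from the 2-benzyloxypyridinium salt under neutral conditions (MgO as acid scavenger), a known method for base- and acid-sensitive alcohols. No alkoxide is formed next to the TBS ether, so the 1,2-silyl shift that NaH/BnBr would risk cannot start.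

Step 6
Reactants: 6 tert-butyl{[(1S,2R)-2-(benzyloxy)-5-(trimethylsilyl)-1-[3,4,5-tris(benzyloxy)phenyl]pent-4-yn-1-yl]oxy}dimethylsilane
Product: 7 tert-butyl{[(1S,2R)-2-(benzyloxy)-1-[3,4,5-tris(benzyloxy)phenyl]pent-4-yn-1-yl]oxy}dimethylsilane
Conditions: K2CO3, MeOH/THF, rt
Reagents that add atoms: none
Why: Base-catalysed methanolysis of the C(sp)–Si bond (protodesilylation); the TBS ether is stable to K2CO3 in methanol and no free hydroxyl is present that could accept a migrating silyl group.

Step 7
Reactants: 7 tert-butyl{[(1S,2R)-2-(benzyloxy)-1-[3,4,5-tris(benzyloxy)phenyl]pent-4-yn-1-yl]oxy}dimethylsilane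
Product: 10 triisopropyl{[(4R,5S)-4-(benzyloxy)-5-(TBS-oxy)-5-[3,4,5-tris(benzyloxy)phenyl]pent-1-yn-1-yl]oxy}silane, via lithium acetylide 8 (not isolated), via lithium ynolate 9 (not isolated)
Conditions: LiN(SiMe3)2 (2.2 equiv), THF, −78 °C; t-BuOOH (1.0 equiv), −78 → 0 °C; i-Pr3SiOTf, −78 °C
Reagents that add atoms: tert-butyl hydroperoxide, CC(C)(C)OO; triisopropylsilyl triflate, CC(C)[Si](OS(=O)(=O)C(F)(F)F)(C(C)C)C(C)C
Why: Known oxidation of a lithium acetylide by t-BuOOLi: deprotonation gives 8, electrophilic oxygen transfer to the acetylide carbon gives ynolate 9, and the bulky silyl triflate silylates 9 on oxygen to the siloxyalkyne. Benzyl ethers and the TBS ether are inert to the amide base at −78 °C, and the stereocentres are remote from the reacting carbons.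

Step 8
Reactants: 11 3-ethoxycyclobut-2-en-1-one; 12 prop-2-en-1-ol (allyl alcohol)
Product: 13 3-(allyloxy)cyclobut-2-en-1-one
Conditions: 12 (solvent, large excess), TsOH (cat.), 25 °C; concentrate and repeat once
Reagents that add atoms: none
Why: Acid-catalysed alkoxy exchange on a vinylogous ester by addition–elimination at C3, the position at which 11 is known to take up water and amines; the excess of 12 and removal of ethanol displace the equilibrium. The allyl ether is chosen because it should survive heat, fluoride and Mitsunobu conditions and is later removed under neutral palladium catalysis.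

Step 9
Reactants: 10 triisopropyl{[(4R,5S)-4-(benzyloxy)-5-(TBS-oxy)-5-[3,4,5-tris(benzyloxy)phenyl]pent-1-yn-1-yl]oxy}silane; 13 3-(allyloxy)cyclobut-2-en-1-one
Product: 18 5-(allyloxy)-2-{(2R,3S)-2-(benzyloxy)-3-(TBS-oxy)-3-[3,4,5-tris(benzyloxy)phenyl]propyl}-3-(TIPS-oxy)phenol, via vinylketene 14 (not isolated), via 4-vinylcyclobutenone 15 (not isolated), via dienylketene 16 (not isolated), via cyclohexadienone 17 (not isolated)
Conditions: PhMe, 80 → 110 °C, sealed vessel; 13 (1.5 equiv) added in portions
Reagents that add atoms: none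
Why: Heating opens 13 by a 4π electrocyclic reaction to vinylketene 14. Siloxyalkyne 10 adds to the ketene C=C bond in a polar (2+2) cycloaddition in which its nucleophilic, chain-bearing carbon bonds to the ketene carbonyl carbon (C4a–C8a) and its oxygen-bearing carbon bonds to the ketene alpha carbon (C5–C6), giving 15. 15 opens again (4π) to dienylketene 16, which closes ring A by 6π electrocyclisation (C8–C8a) to 17, and 17 tautomerises to phenol 18. The closest known reaction type is the Danheiser benzannulation of cyclobutenones with trialkylsilyloxyalkynes to resorcinol monosilyl ethers; 3-silyloxycyclobutenones are known partners, so a 3-alkoxy group lies within the class, although its vinylogous ester stabilisation is expected to raise the temperature of the first ring opening. Ring A is the only ring closed, and it closes by a 6π electrocyclisation of a dienylketene and not by substitution on an existing arene. No stereocentre is created (the sp3 ring carbon of 15 is erased on ring opening), and the two existing ones are ether-protected carbinol carbons that should be inert in neutral toluene at this temperature. The step needs regioselectivity in the (2+2) event, which the matched polarity of the ketene (electrophilic at the carbonyl carbon) and the siloxyalkyne (nucleophilic at the carbon beta to oxygen) secures; this places C4 between the free hydroxyl (O1) and the silyloxy group (O5) and the allyloxy group (O7) para to C4. It also needs the ketene to react with the ynol ether faster than with the allyl alkene, the product phenol or itself, which the high nucleophilicity of the siloxyalkyne and the low ketene concentration from portionwise addition of 13 should secure.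

Step 10
Reactants: 18 5-(allyloxy)-2-{(2R,3S)-2-(benzyloxy)-3-(TBS-oxy)-3-[3,4,5-tris(benzyloxy)phenyl]propyl}-3-(TIPS-oxy)phenol
Product: 19 5-(allyloxy)-2-{(2R,3S)-2-(benzyloxy)-3-hydroxy-3-[3,4,5-tris(benzyloxy)phenyl]propyl}benzene-1,3-diol
Conditions: Bu4NF, THF, 0 °C → rt; pH 7 buffer
Reagents that add atoms: none
Why: Fluoride-mediated desilylation of the aryl TIPS ether and the secondary TBS ether in one operation; no selectivity between the two silicon groups is wanted, because O1–H and O5–H are equivalent in 19. 19 is kept from acid, which would cyclise it through the benzylic cation without stereocontrol, and is used directly.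

Step 11
Reactants: 19 5-(allyloxy)-2-{(2R,3S)-2-(benzyloxy)-3-hydroxy-3-[3,4,5-tris(benzyloxy)phenyl]propyl}benzene-1,3-diol
Product: 20 (2R,3R)-7-(allyloxy)-3-(benzyloxy)-2-[3,4,5-tris(benzyloxy)phenyl]chroman-5-ol
Conditions: PPh3, DIAD, THF, 0 °C → rt
Reagents that add atoms: none
Why: Intramolecular Mitsunobu etherification, known for 1-aryl-3-(2-hydroxyaryl)propane-1,2-diol derivatives: the benzylic hydroxyl is the only alcohol and is displaced as its oxyphosphonium by a ring A phenoxide in a 6-exo-tet SN2 step with inversion, which turns the (S)-carbinol into (2R) and the erythro chain into the 2,3-cis chroman; C3 is not touched. The two ring A hydroxyls are exchanged by rotation about the C4–C4a bond, so either gives 20, and the beta-benzyloxy group inductively disfavours the ionisation that would erode the inversion.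

Step 12
Reactants: 20 (2R,3R)-7-(allyloxy)-3-(benzyloxy)-2-[3,4,5-tris(benzyloxy)phenyl]chroman-5-ol
Product: 21 (2R,3R)-7-(allyloxy)-3,5-bis(benzyloxy)-2-[3,4,5-tris(benzyloxy)phenyl]chromane
Conditions: BnBr, K2CO3, DMF, rt
Reagents that add atoms: benzyl bromide, BrCc1ccccc1
Why: Williamson etherification of the remaining phenol (O5) under mild carbonate conditions; ring B carries no free para-hydroxyl, so C2 cannot epimerise through a quinone methide.

Step 13
Reactants: 21 (2R,3R)-7-(allyloxy)-3,5-bis(benzyloxy)-2-[3,4,5-tris(benzyloxy)phenyl]chromane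
Product: 22 (2R,3R)-3,5-bis(benzyloxy)-2-[3,4,5-tris(benzyloxy)phenyl]chroman-7-ol
Conditions: Pd(PPh3)4 (cat.), morpholine, THF, rt
Reagents that add atoms: none
Why: Tsuji–Trost-type deallylation: zerovalent palladium ionises the allyl aryl ether to a π-allyl complex and the O7 phenoxide, and morpholine traps the allyl unit irreversibly. The neutral conditions leave the benzyl ethers and the electron-rich positions C4, C6 and C8 untouched.

Step 14
Reactants: 22 (2R,3R)-3,5-bis(benzyloxy)-2-[3,4,5-tris(benzyloxy)phenyl]chroman-7-ol; 23 3,4,5-tris(benzyloxy)benzoic acid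
Product: 24 (2R,3R)-3,5-bis(benzyloxy)-2-[3,4,5-tris(benzyloxy)phenyl]chroman-7-yl 3,4,5-tris(benzyloxy)benzoate
Conditions: EDC·HCl, DMAP, CH2Cl2, rt
Reagents that add atoms: none
Why: Steglich esterification (carbodiimide activation, DMAP acyl transfer) of the only free hydroxyl, the unhindered O7 phenol, with acid 23.

Step 15
Reactants: 24 (2R,3R)-3,5-bis(benzyloxy)-2-[3,4,5-tris(benzyloxy)phenyl]chroman-7-yl 3,4,5-tris(benzyloxy)benzoate
Product: 25 epigallocatechin 7-O-gallate, (2R,3R)-3,5-dihydroxy-2-(3,4,5-trihydroxyphenyl)chroman-7-yl 3,4,5-trihydroxybenzoate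
Conditions: H2 (1 atm), Pd(OH)2/C, THF/MeOH, rt, then handling under argon
Reagents that add atoms: none
Why: Hydrogenolysis of the eight O-benzyl groups over Pd(OH)2 under neutral conditions, the established last step for benzylated catechin gallates; the aryl ester, the C2–O1 bond and both stereocentres should not be affected. The product is kept under argon because the free pyrogallol units oxidise in air.

## Compound list

1 | 3,4,5-tris(benzyloxy)benzaldehyde | O=Cc1cc(OCc2ccccc2)c(OCc2ccccc2)c(OCc2ccccc2)c1 | starting material
2 | (±)-1-[3,4,5-tris(benzyloxy)phenyl]prop-2-en-1-ol | C=CC(O)c1cc(OCc2ccccc2)c(OCc2ccccc2)c(OCc2ccccc2)c1 | intermediate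
3 | (S)-[(2R)-oxiran-2-yl][3,4,5-tris(benzyloxy)phenyl]methanol | O[C@H]([C@H]1CO1)c1cc(OCc2ccccc2)c(OCc2ccccc2)c(OCc2ccccc2)c1 | intermediate
4 | tert-butyldimethyl{(S)-[(2R)-oxiran-2-yl][3,4,5-tris(benzyloxy)phenyl]methoxy}silane | CC(C)(C)[Si](C)(C)O[C@H]([C@H]1CO1)c1cc(OCc2ccccc2)c(OCc2ccccc2)c(OCc2ccccc2)c1 | intermediate
5 | (1S,2R)-1-(TBS-oxy)-5-(trimethylsilyl)-1-[3,4,5-tris(benzyloxy)phenyl]pent-4-yn-2-ol | C[Si](C)(C)C#CC[C@@H](O)[C@@H](O[Si](C)(C)C(C)(C)C)c1cc(OCc2ccccc2)c(OCc2ccccc2)c(OCc2ccccc2)c1 | intermediate
6 | tert-butyl{[(1S,2R)-2-(benzyloxy)-5-(trimethylsilyl)-1-[3,4,5-tris(benzyloxy)phenyl]pent-4-yn-1-yl]oxy}dimethylsilane | C[Si](C)(C)C#CC[C@@H](OCc1ccccc1)[C@@H](O[Si](C)(C)C(C)(C)C)c1cc(OCc2ccccc2)c(OCc2ccccc2)c(OCc2ccccc2)c1 | intermediate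
7 | tert-butyl{[(1S,2R)-2-(benzyloxy)-1-[3,4,5-tris(benzyloxy)phenyl]pent-4-yn-1-yl]oxy}dimethylsilane | C#CC[C@@H](OCc1ccccc1)[C@@H](O[Si](C)(C)C(C)(C)C)c1cc(OCc2ccccc2)c(OCc2ccccc2)c(OCc2ccccc2)c1 | intermediate
8 | lithium acetylide of 7 | [Li]C#CC[C@@H](OCc1ccccc1)[C@@H](O[Si](C)(C)C(C)(C)C)c1cc(OCc2ccccc2)c(OCc2ccccc2)c(OCc2ccccc2)c1 | intermediate
9 | lithium ynolate, lithium (4R,5S)-4-(benzyloxy)-5-(TBS-oxy)-5-[3,4,5-tris(benzyloxy)phenyl]pent-1-yn-1-olate | [Li]OC#CC[C@@H](OCc1ccccc1)[C@@H](O[Si](C)(C)C(C)(C)C)c1cc(OCc2ccccc2)c(OCc2ccccc2)c(OCc2ccccc2)c1 | intermediate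
10 | triisopropyl{[(4R,5S)-4-(benzyloxy)-5-(TBS-oxy)-5-[3,4,5-tris(benzyloxy)phenyl]pent-1-yn-1-yl]oxy}silane | CC(C)[Si](OC#CC[C@@H](OCc1ccccc1)[C@@H](O[Si](C)(C)C(C)(C)C)c1cc(OCc2ccccc2)c(OCc2ccccc2)c(OCc2ccccc2)c1)(C(C)C)C(C)C | intermediate
11 | 3-ethoxycyclobut-2-en-1-one | CCOC1=CC(=O)C1 | starting material
12 | prop-2-en-1-ol (allyl alcohol) | C=CCO | starting material
13 | 3-(allyloxy)cyclobut-2-en-1-one | C=CCOC1=CC(=O)C1 | intermediate
14 | 3-(allyloxy)buta-1,3-dien-1-one (vinylketene) | C=CCOC(=C)C=C=O | intermediate
15 | 4-[1-(allyloxy)ethenyl]-2-{(2R,3S)-2-(benzyloxy)-3-(TBS-oxy)-3-[3,4,5-tris(benzyloxy)phenyl]propyl}-3-(TIPS-oxy)cyclobut-2-en-1-one (mixture at the ring sp3 carbon) | C=CCOC(=C)C1C(=O)C(C[C@@H](OCc2ccccc2)[C@@H](O[Si](C)(C)C(C)(C)C)c2cc(OCc3ccccc3)c(OCc3ccccc3)c(OCc3ccccc3)c2)=C1O[Si](C(C)C)(C(C)C)C(C)C | intermediate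
16 | (3E)-5-(allyloxy)-2-{(2R,3S)-2-(benzyloxy)-3-(TBS-oxy)-3-[3,4,5-tris(benzyloxy)phenyl]propyl}-3-(TIPS-oxy)hexa-1,3,5-trien-1-one (dienylketene) | C=CCOC(=C)/C=C(/O[Si](C(C)C)(C(C)C)C(C)C)C(=C=O)C[C@@H](OCc1ccccc1)[C@@H](O[Si](C)(C)C(C)(C)C)c1cc(OCc2ccccc2)c(OCc2ccccc2)c(OCc2ccccc2)c1 | intermediate
17 | 5-(allyloxy)-2-{(2R,3S)-2-(benzyloxy)-3-(TBS-oxy)-3-[3,4,5-tris(benzyloxy)phenyl]propyl}-3-(TIPS-oxy)cyclohexa-2,4-dien-1-one | O=C1CC(OCC=C)=CC(O[Si](C(C)C)(C(C)C)C(C)C)=C1C[C@@H](OCc1ccccc1)[C@@H](O[Si](C)(C)C(C)(C)C)c1cc(OCc2ccccc2)c(OCc2ccccc2)c(OCc2ccccc2)c1 | intermediate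
18 | 5-(allyloxy)-2-{(2R,3S)-2-(benzyloxy)-3-(TBS-oxy)-3-[3,4,5-tris(benzyloxy)phenyl]propyl}-3-(TIPS-oxy)phenol | C=CCOc1cc(O)c(C[C@@H](OCc2ccccc2)[C@@H](O[Si](C)(C)C(C)(C)C)c2cc(OCc3ccccc3)c(OCc3ccccc3)c(OCc3ccccc3)c2)c(O[Si](C(C)C)(C(C)C)C(C)C)c1 | intermediate
19 | 5-(allyloxy)-2-{(2R,3S)-2-(benzyloxy)-3-hydroxy-3-[3,4,5-tris(benzyloxy)phenyl]propyl}benzene-1,3-diol | C=CCOc1cc(O)c(C[C@@H](OCc2ccccc2)[C@@H](O)c2cc(OCc3ccccc3)c(OCc3ccccc3)c(OCc3ccccc3)c2)c(O)c1 | intermediate
20 | (2R,3R)-7-(allyloxy)-3-(benzyloxy)-2-[3,4,5-tris(benzyloxy)phenyl]chroman-5-ol | C=CCOc1cc(O)c2c(c1)O[C@H](c1cc(OCc3ccccc3)c(OCc3ccccc3)c(OCc3ccccc3)c1)[C@H](OCc1ccccc1)C2 | intermediate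
21 | (2R,3R)-7-(allyloxy)-3,5-bis(benzyloxy)-2-[3,4,5-tris(benzyloxy)phenyl]chromane | C=CCOc1cc(OCc2ccccc2)c2c(c1)O[C@H](c1cc(OCc3ccccc3)c(OCc3ccccc3)c(OCc3ccccc3)c1)[C@H](OCc1ccccc1)C2 | intermediate
22 | (2R,3R)-3,5-bis(benzyloxy)-2-[3,4,5-tris(benzyloxy)phenyl]chroman-7-ol | Oc1cc(OCc2ccccc2)c2c(c1)O[C@H](c1cc(OCc3ccccc3)c(OCc3ccccc3)c(OCc3ccccc3)c1)[C@H](OCc1ccccc1)C2 | intermediate
23 | 3,4,5-tris(benzyloxy)benzoic acid | OC(=O)c1cc(OCc2ccccc2)c(OCc2ccccc2)c(OCc2ccccc2)c1 | starting material
24 | (2R,3R)-3,5-bis(benzyloxy)-2-[3,4,5-tris(benzyloxy)phenyl]chroman-7-yl 3,4,5-tris(benzyloxy)benzoate | O=C(Oc1cc(OCc2ccccc2)c2c(c1)O[C@H](c1cc(OCc3ccccc3)c(OCc3ccccc3)c(OCc3ccccc3)c1)[C@H](OCc1ccccc1)C2)c1cc(OCc2ccccc2)c(OCc2ccccc2)c(OCc2ccccc2)c1 | intermediate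
25 | epigallocatechin 7-O-gallate | O=C(Oc1cc(O)c2c(c1)O[C@H](c1cc(O)c(O)c(O)c1)[C@H](O)C2)c1cc(O)c(O)c(O)c1 | target

## Step count and least certain steps

Total step count: 15. Longest linear sequence: 14 steps (steps 1–7 and 9–15, from 1 to 25). Step 8 is a one-step branch.

Step 9 (key step). The first ring opening of 13 may be too slow, because its vinylogous ester stabilisation is lost in the ketene. The temperature then needed could let the siloxyalkyne rearrange, or let the small amount of ketene be consumed by the product phenol or by dimerisation. Fallback, setting out from 12 and 10 and returning at 18: the vinylketene is made by elimination instead of ring opening. The sodium alkoxide of 12 (NaH, THF) adds to (2E)-3-chlorobut-2-enoic acid and expels chloride to give (2E)-3-(allyloxy)but-2-enoic acid F1. Oxalyl chloride with a trace of DMF converts F1 into (2E)-3-(allyloxy)but-2-enoyl chloride F2. Et3N is then added slowly to F2 and 10 in toluene at room temperature, so that 1,4-dehydrochlorination generates 14 without any ring opening. 10 captures 14 to give 15, and warming to 80 °C carries 15 through 16 and 17 to 18.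

Step 8. The acid may promote ring cleavage of the strained vinylogous ester by the alcohol (attack at the carbonyl carbon) faster than exchange at C3, or the exchange may stop short of completion. Fallback, setting out from 11 and returning at 13: cold dilute aqueous HCl hydrolyses 11 to cyclobutane-1,3-dione F3. The acidic enol of F3 is then O-allylated with 12 under Mitsunobu conditions (PPh3, DIAD, THF, 0 °C) to give 13.

Step 2. Oxygen transfer to a monosubstituted alkene is slow. The rate difference between the enantiomers may therefore be too small, or the electron-rich benzylic epoxy alcohol may be opened at titanium during the long reaction time. Fallback, setting out from 2 and returning at 3: resolution and epoxidation are separated. CAL-B lipase with vinyl acetate should acetylate the (R)-configured half of 2 to (1R)-1-[3,4,5-tris(benzyloxy)phenyl]prop-2-en-1-yl acetate F4, which is separated from the untouched (S)-alcohol. K2CO3 in MeOH releases (1R)-1-[3,4,5-tris(benzyloxy)phenyl]prop-2-en-1-ol F5. Epoxidation of F5 with Ti(OiPr)4, L-(+)-diisopropyl tartrate and t-BuOOH is then a matched, purely diastereoselective reaction that can be run to full conversion in a short time, giving 3.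

Step 5. Benzyl transfer to the hindered secondary hydroxyl may be slower than C-benzylation of the electron-rich tris(benzyloxy)phenyl ring, and a change to alkoxide conditions would open the way to 1,2-migration of the silyl group. Fallback, setting out from 3 and returning at 7: the silyl group is introduced only after the benzyl ether.
- 3,4-Dihydro-2H-pyran with pyridinium tosylate gives 2-{(S)-[(2R)-oxiran-2-yl][3,4,5-tris(benzyloxy)phenyl]methoxy}oxane F6 (mixture at the acetal carbon).
- The lithium acetylide–ethylenediamine complex in DMSO opens the epoxide at its CH2 carbon to (1S,2R)-1-(oxan-2-yloxy)-1-[3,4,5-tris(benzyloxy)phenyl]pent-4-yn-2-ol F7.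
- An acetal cannot migrate to the neighbouring alkoxide, so NaH, BnBr and Bu4NI in THF give 2-{[(1S,2R)-2-(benzyloxy)-1-[3,4,5-tris(benzyloxy)phenyl]pent-4-yn-1-yl]oxy}oxane F8.
- Pyridinium tosylate in MeOH removes the acetal to give (1S,2R)-2-(benzyloxy)-1-[3,4,5-tris(benzyloxy)phenyl]pent-4-yn-1-ol F9, and TBSCl with imidazole returns to 7.

## Further compounds

F1 | step 9 | (2E)-3-(allyloxy)but-2-enoic acid | C=CCO/C(C)=C/C(=O)O
F2 | step 9 | (2E)-3-(allyloxy)but-2-enoyl chloride | C=CCO/C(C)=C/C(=O)Cl
F3 | step 8 | cyclobutane-1,3-dione | O=C1CC(=O)C1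
F4 | step 2 | (1R)-1-[3,4,5-tris(benzyloxy)phenyl]prop-2-en-1-yl acetate | C=C[C@@H](OC(C)=O)c1cc(OCc2ccccc2)c(OCc2ccccc2)c(OCc2ccccc2)c1
F5 | step 2 | (1R)-1-[3,4,5-tris(benzyloxy)phenyl]prop-2-en-1-ol | C=C[C@@H](O)c1cc(OCc2ccccc2)c(OCc2ccccc2)c(OCc2ccccc2)c1
F6 | step 5 | 2-{(S)-[(2R)-oxiran-2-yl][3,4,5-tris(benzyloxy)phenyl]methoxy}oxane | C1CCC(OC1)O[C@H]([C@H]1CO1)c1cc(OCc2ccccc2)c(OCc2ccccc2)c(OCc2ccccc2)c1
F7 | step 5 | (1S,2R)-1-(oxan-2-yloxy)-1-[3,4,5-tris(benzyloxy)phenyl]pent-4-yn-2-ol | C#CC[C@@H](O)[C@@H](OC1CCCCO1)c1cc(OCc2ccccc2)c(OCc2ccccc2)c(OCc2ccccc2)c1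
F8 | step 5 | 2-{[(1S,2R)-2-(benzyloxy)-1-[3,4,5-tris(benzyloxy)phenyl]pent-4-yn-1-yl]oxy}oxane | C#CC[C@@H](OCc1ccccc1)[C@@H](OC1CCCCO1)c1cc(OCc2ccccc2)c(OCc2ccccc2)c(OCc2ccccc2)c1
F9 | step 5 | (1S,2R)-2-(benzyloxy)-1-[3,4,5-tris(benzyloxy)phenyl]pent-4-yn-1-ol | C#CC[C@@H](OCc1ccccc1)[C@@H](O)c1cc(OCc2ccccc2)c(OCc2ccccc2)c(OCc2ccccc2)c1
A1 | alternative 1 | 2,3-cis-3-(trans-4,5-dicyclohexyl-1,3,2-dioxaborolan-2-yl)-5-hydroxy-2-[3,4,5-tris(benzyloxy)phenyl]chroman-7-yl 3,4,5-tris(benzyloxy)benzoate | O=C(Oc1cc(O)c2c(c1)O[C@H](c1cc(OCc3ccccc3)c(OCc3ccccc3)c(OCc3ccccc3)c1)[C@H](B1OC(C3CCCCC3)C(C3CCCCC3)O1)C2)c1cc(OCc2ccccc2)c(OCc2ccccc2)c(OCc2ccccc2)c1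
A2 | alternative 1 | 3,5-dihydroxy-4-[(phenylsulfanyl)methyl]phenyl 3,4,5-tris(benzyloxy)benzoate | O=C(Oc1cc(O)c(CSc2ccccc2)c(O)c1)c1cc(OCc2ccccc2)c(OCc2ccccc2)c(OCc2ccccc2)c1
A3 | alternative 1 | 5-hydroxy-4-methylidene-3-oxocyclohexa-1,5-dien-1-yl 3,4,5-tris(benzyloxy)benzoate (ortho-quinone methide) | C=C1C(=O)C=C(OC(=O)c2cc(OCc3ccccc3)c(OCc3ccccc3)c(OCc3ccccc3)c2)C=C1O
A4 | alternative 1 | trans-4,5-dicyclohexyl-2-{(Z)-2-[3,4,5-tris(benzyloxy)phenyl]ethenyl}-1,3,2-dioxaborolane (one enantiomer; configuration of the diol not encoded in the SMILES of A1 and A4) | B1(OC(C2CCCCC2)C(C2CCCCC2)O1)/C=C\c1cc(OCc2ccccc2)c(OCc2ccccc2)c(OCc2ccccc2)c1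
A5 | alternative 2 | rac-5-(benzyloxy)-3-oxo-2-[3,4,5-tris(benzyloxy)phenyl]chroman-7-yl 3,4,5-tris(benzyloxy)benzoate | O=C(Oc1cc(OCc2ccccc2)c2c(c1)OC(c1cc(OCc3ccccc3)c(OCc3ccccc3)c(OCc3ccccc3)c1)C(=O)C2)c1cc(OCc2ccccc2)c(OCc2ccccc2)c(OCc2ccccc2)c1
A6 | alternative 2 | rac-4-(benzyloxy)-3-oxo-2-[3,4,5-tris(benzyloxy)phenyl]-2,3-dihydro-1-benzofuran-6-yl 3,4,5-tris(benzyloxy)benzoate | O=C(Oc1cc(OCc2ccccc2)c2c(c1)OC(c1cc(OCc3ccccc3)c(OCc3ccccc3)c(OCc3ccccc3)c1)C2=O)c1cc(OCc2ccccc2)c(OCc2ccccc2)c(OCc2ccccc2)c1
A7 | alternative 3 | (2R)-3,5-bis(benzyloxy)-2-[3,4,5-tris(benzyloxy)phenyl]-7-(triisopropylsilyloxy)-2H-chromene | CC(C)[Si](Oc1cc(OCc2ccccc2)c2C=C(OCc3ccccc3)[C@@H](c3cc(OCc4ccccc4)c(OCc4ccccc4)c(OCc4ccccc4)c3)Oc2c1)(C(C)C)C(C)C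
A8 | alternative 3 | {3-(benzyloxy)-5-{[(1R)-2-(benzyloxy)-1-[3,4,5-tris(benzyloxy)phenyl]prop-2-en-1-yl]oxy}-4-ethenylphenoxy}triisopropylsilane | CC(C)[Si](Oc1cc(OCc2ccccc2)c(C=C)c(O[C@H](c2cc(OCc3ccccc3)c(OCc3ccccc3)c(OCc3ccccc3)c2)C(=C)OCc2ccccc2)c1)(C(C)C)C(C)C
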